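**Plan**

Ring names: A = central benzene (C1 CH2Ar, C2 OH, C3 CH2, C4 O, C5 CH2, C6 O). B and C = the dihydropyran rings on C3/C4 and C5/C6. D and E = their tetrahydrofuran rings. F/G = the dihydrobenzofuran.
Cuts: (a) C1–CH2Ar (Friedel–Crafts); (b) C2–OH back to C2–Cl; (c) both ketal C–OAr and ketal C–CH3 bonds, with the two benzylic CH2 groups raised to C=O; (d) in rings B and C the bond from benzylic C to ring-fusion C and the bond from aryl C to O. This leaves 4,6-dichloro-2-fluoroisophthaloyl dichloride and two molecules of (R)-4-methylbutyrolactone.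
Enabling feature: C2, C4 and C6 of ring A are mutually meta, and each is ortho or para to both C3 and C5, so two acyl groups on C3/C5 activate all three C–halogen bonds. Acyl carbon plus ortho C–halogen is a 1,3-dielectrophile that fits the 1,3-C,O-dinucleophile of a lactone enolate (α-carbon and carbonyl oxygen).
Forward: rings D and E come with the lactone. Rings B and C close on ring A in one operation, F on C4 before Cl on C6, which gives the angular fusion and keeps Cl on C2 as a masked phenol. Then come CH3 onto the ketal carbons, removal of the two carbonyl helpers, Cl to OH, and union with the F/G fragment last.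
Stereochemistry: the two C-methyl centres come from the (R)-lactone. The ring-fusion CH and ketal carbon of both units are set by acid equilibration under control of that methyl group. The dihydrobenzofuran centre comes from a Shi epoxidation and an invertive 5-exo epoxide opening.

Key step: step 4

Assumption: (R)-4-methyldihydrofuran-2(3H)-one of high enantiomeric purity is taken as a catalogue compound; it is the only chiral starting material.

Step 1
Reactants: 1 1,3-dichloro-5-fluorobenzene
Product: 3 2,4-dichloro-6-fluorobenzoic acid, via aryllithium 2 (not isolated)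
Conditions: LiN(iPr)2, THF, −78 °C; CO2; aq HCl
Reagents that add atoms: carbon dioxide, O=C=O
Why: Directed ortho-metalation removes the most acidic proton, the one flanked by F and Cl, and carboxylation of the aryllithium fixes the first future benzylic carbon.

Step 2
Reactants: 3 2,4-dichloro-6-fluorobenzoic acid
Product: 5 4,6-dichloro-2-fluoroisophthalic acid, via lithio carboxylate 4 (not isolated)
Conditions: LiN(iPr)2 (2.2 equiv), THF, −78 °C; CO2; aq HCl
Reagents that add atoms: carbon dioxide, O=C=O
Why: A second directed ortho-metalation of the lithium carboxylate again takes the C–H flanked by F and Cl, so carboxylation places F between the two carboxyl groups.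

Step 3
Reactants: 5 4,6-dichloro-2-fluoroisophthalic acid
Product: 6 4,6-dichloro-2-fluoroisophthaloyl dichloride
Conditions: (COCl)2, DMF (cat.), CH2Cl2, 0 °C → rt
Reagents that add atoms: oxalyl chloride, ClC(=O)C(Cl)=O
Why: Standard acid chloride formation through the Vilsmeier-type chloroiminium species, to which the aryl halides are inert.

Step 4
Reactants: 6 4,6-dichloro-2-fluoroisophthaloyl dichloride; 7 (R)-4-methyldihydrofuran-2(3H)-one (2.1 equiv)
Product: 11 angular chloro-bis(2,3-dihydrofuro[2,3-b]chromen-4-one), via lithium enolate 8 (not isolated), via bis(keto lactone) dienolate 9 (not isolated), via monocyclised furochromenone 10 (not isolated)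
Conditions: 7, LiN(SiMe3)2 (4.3 equiv), THF, −78 °C; add 6, −78 → 0 °C; then DMF, 90 °C, same flask; H2O
Reagents that add atoms: none
Why: Enolate 8 attacks each acyl chloride of 6 at carbon (crossed Claisen acylation, new bond from benzylic C to ring-fusion C), the second equivalent of LiN(SiMe3)2 converts each β-keto lactone of 9 into its enolate, and the lactone-carbonyl oxygen of that enolate then displaces the ortho halide by addition–elimination (new aryl C–O bond). The closest known reaction type is the tandem C-acylation/SNAr ring closure of o-halobenzoyl chlorides with ester, malonate or enaminoester nucleophiles that gives 2-alkoxychromones, chromones and 4-quinolones (Grohe–Heitzer type). Both 4-pyranone rings close in the 6-exo-trig mode of an intramolecular SNAr, ring B on the C–F carbon and then ring C on a C–Cl carbon. No stereocentre is formed, because the α-carbon of each lactone ends up sp2 and the (R)-methyl-bearing carbon, which is not acidic in 8 to 11, is carried through unchanged. Chemoselectivity lies in the substrate: the enolate carbon cannot reach the ring (a four-membered ring would result), so only oxygen cyclises, and no methyl ketone is present that could arylate at carbon. Regioselectivity rests on fluoride leaving much faster than chloride: whichever arm closes first takes the fluoride between the two acyl groups, the other arm can then reach only its outer chloride, so the angular isomer forms and the last chloride stays as the masked phenol.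

Step 5
Reactants: 11 angular chloro-bis(2,3-dihydrofuro[2,3-b]chromen-4-one)
Product: 12 (4-chloro-2,6-dihydroxy-1,3-phenylene)bis{[(4R)-2,4-dimethyl-4,5-dihydrofuran-3-yl]methanone}
Conditions: Me2CuLi (from MeLi and CuI, 5 equiv), Et2O–THF, −78 → −20 °C; aq NH4Cl
Reagents that add atoms: lithium dimethylcuprate, [Li+].C[Cu-]C
Why: Proposed new method: the future ketal carbon of each 2-alkoxy-4-pyranone is the β-carbon of an enone that carries an aryloxide leaving group, so Me2CuLi should add there and the enolate should expel the better nucleofuge (the ring A aryloxide, not the alkoxide) to give the 3-aroyl-2-methyl-4,5-dihydrofuran without forming a stereocentre; the closest known reaction type is the conjugate addition–elimination of Gilman cuprates with β-alkoxy, β-acyloxy and β-halo enones and with α-oxoketene dithioacetals.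

Step 6
Reactants: 12 (4-chloro-2,6-dihydroxy-1,3-phenylene)bis{[(4R)-2,4-dimethyl-4,5-dihydrofuran-3-yl]methanone}
Product: 14 chloro-bis(2H-chromene ketal), via bis(allylic alcohol) 13 (not isolated)
Conditions: iBu2AlH (6 equiv), CH2Cl2, −78 → 0 °C; aq potassium sodium tartrate; crude 13, PPTS (10 mol %), 4 Å MS, CH2Cl2, rt
Reagents that add atoms: none
Why: 1,2-Reduction of a vinylogous ester (as in the Stork–Danheiser sequence) gives benzylic/allylic alcohols that ionise with mild acid to vinylogous o-quinone methides and close by oxa-6π electrocyclisation (the flav-3-ene synthesis from reduced 2'-hydroxychalcones); closure is reversible, so the C3 arm settles on O–C4 and the C5 arm on O–C6 because C2 carries Cl, and the configuration of the new ketal carbons is not yet decisive.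

Step 7
Reactants: 14 chloro-bis(2H-chromene ketal)
Product: 15 chloro-bis(furochroman ketal)
Conditions: H2 (1 atm), PtO2, EtOAc, rt; filter; BF3·OEt2 (0.2 equiv), MgSO4, Et2O, 0 °C
Reagents that add atoms: none
Why: Catalytic hydrogenation of the two 2H-chromene double bonds followed by Lewis-acid ketal equilibration (reversible opening to the oxocarbenium ion and the 3-benzyl-4,5-dihydrofuran) should set ring-fusion CH and ketal carbon of both units under thermodynamic control, cis-fused with the benzylic CH2 trans to the neighbouring C-methyl group, while Cl on C2 leaves no other phenol to which a ketal could migrate.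

Step 8
Reactants: 15 chloro-bis(furochroman ketal)
Product: 16 bis(furochroman ketal) phenol
Conditions: Pd2(dba)3, tBuXPhos, KOH, 1,4-dioxane–H2O, 100 °C; NaH2PO4 buffer
Reagents that add atoms: potassium hydroxide, [K+].[OH-]
Why: Palladium-catalysed hydroxylation of an aryl chloride (Buchwald–Hartwig-type C–O coupling with hydroxide) needs only aqueous base, to which the ketals and all stereocentres are inert.

Step 9
Reactants: 17 4-bromophenol; 18 prenyl bromide (1-bromo-3-methylbut-2-ene)
Product: 19 4-bromo-2-(3-methylbut-2-en-1-yl)phenol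
Conditions: NaH, toluene, 0 °C → rt
Reagents that add atoms: none
Why: ortho-C-Alkylation of a sodium phenoxide ion pair in a non-polar solvent, where the shielded oxygen leaves the ortho carbon as the nucleophilic site toward the allylic halide.

Step 10
Reactants: 19 4-bromo-2-(3-methylbut-2-en-1-yl)phenol
Product: 20 [4-bromo-2-(3-methylbut-2-en-1-yl)phenoxy](tert-butyl)dimethylsilane
Conditions: tBuMe2SiCl, imidazole, DMF, rt
Reagents that add atoms: tert-butyldimethylsilyl chloride, CC(C)(C)[Si](C)(C)Cl
Why: Standard silylation keeps the phenol from being oxidised and from opening the epoxide prematurely in the next step.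

Step 11
Reactants: 20 [4-bromo-2-(3-methylbut-2-en-1-yl)phenoxy](tert-butyl)dimethylsilane
Product: 21 (R)-{4-bromo-2-[(3,3-dimethyloxiran-2-yl)methyl]phenoxy}(tert-butyl)dimethylsilane
Conditions: D-fructose-derived Shi ketone (0.3 equiv), KHSO5 (as 2KHSO5·KHSO4·K2SO4), K2CO3, Na2B4O7 buffer, Bu4NHSO4, MeCN–CH2(OMe)2–H2O, 0 °C
Reagents that add atoms: potassium peroxymonosulfate, [K+].[O-]S(=O)(=O)OO
Why: Shi epoxidation of a trisubstituted alkene, in which the spiro transition state of the D-fructose-derived dioxirane should deliver oxygen to the face that gives the (R)-epoxide.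

Step 12
Reactants: 21 (R)-{4-bromo-2-[(3,3-dimethyloxiran-2-yl)methyl]phenoxy}(tert-butyl)dimethylsilane
Product: 23 (S)-2-(5-bromo-2,3-dihydrobenzofuran-2-yl)propan-2-ol, via epoxy phenol 22 (not isolated)
Conditions: Bu4NF, THF, 0 °C → rt; H2O
Reagents that add atoms: none
Why: Desilylation frees the phenoxide, which opens the epoxide at its secondary carbon in a base-mediated 5-exo-tet SN2 reaction with inversion, so the (R)-epoxide gives the (S)-dihydrobenzofuran.

Step 13
Reactants: 23 (S)-2-(5-bromo-2,3-dihydrobenzofuran-2-yl)propan-2-ol
Product: 24 (S)-5-bromo-2-(prop-1-en-2-yl)-2,3-dihydrobenzofuran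
Conditions: SOCl2, pyridine, 0 °C
Reagents that add atoms: none
Why: E2 dehydration of the tertiary chlorosulfite toward one of the six methyl hydrogens gives the isopropenyl group and does not touch the stereocentre.

Step 14
Reactants: 24 (S)-5-bromo-2-(prop-1-en-2-yl)-2,3-dihydrobenzofuran
Product: 26 (S)-[2-(prop-1-en-2-yl)-2,3-dihydrobenzofuran-5-yl]methanol, via aryllithium 25 (not isolated)
Conditions: nBuLi, THF, −78 °C; (CH2O)n, −78 °C → rt; H2O
Reagents that add atoms: paraformaldehyde (reacts as formaldehyde), C=O
Why: Bromine–lithium exchange followed by hydroxymethylation with formaldehyde, with the alkene and the allylic ether inert at low temperature.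

Step 15
Reactants: 16 bis(furochroman ketal) phenol; 26 (S)-[2-(prop-1-en-2-yl)-2,3-dihydrobenzofuran-5-yl]methanol
Product: 27 target CNP0131395.1
Conditions: Sc(OTf)3 (5 mol %), 4 Å MS, CH2Cl2, −20 → 0 °C
Reagents that add atoms: none
Why: Friedel–Crafts benzylation in which the p-alkoxybenzyl alcohol ionises under catalytic Lewis acid and the cation is taken by C1, the only free position of ring A (ortho, ortho and para to its three oxygen substituents), with no stereocentre involved.

**Compound list**

1 | 1,3-dichloro-5-fluorobenzene | Fc1cc(Cl)cc(Cl)c1 | starting material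
2 | 2,4-dichloro-6-fluorophenyllithium (not isolated) | [Li]c1c(F)cc(Cl)cc1Cl | intermediate
3 | 2,4-dichloro-6-fluorobenzoic acid | OC(=O)c1c(F)cc(Cl)cc1Cl | intermediate
4 | lithium 4,6-dichloro-2-fluoro-3-lithiobenzoate (not isolated) | [Li]OC(=O)c1c(F)c([Li])c(Cl)cc1Cl | intermediate
5 | 4,6-dichloro-2-fluoroisophthalic acid | OC(=O)c1c(F)c(C(=O)O)c(Cl)cc1Cl | intermediate
6 | 4,6-dichloro-2-fluoroisophthaloyl dichloride | ClC(=O)c1c(F)c(C(Cl)=O)c(Cl)cc1Cl | intermediate
7 | (R)-4-methyldihydrofuran-2(3H)-one | C[C@H]1COC(=O)C1 | starting material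
8 | lithium enolate of 7, (R)-configured (not isolated) | C[C@H]1COC(O[Li])=C1 | intermediate
9 | 3,3'-(4,6-dichloro-2-fluoro-1,3-phenylenedicarbonyl)bis[(4R)-4-methyldihydrofuran-2(3H)-one], present as its dilithium dienolate, α-carbons stereolabile (not isolated) | O=C(C1C(=O)OC[C@@H]1C)c1c(F)c(C(=O)C2C(=O)OC[C@@H]2C)c(Cl)cc1Cl | intermediate
10 | monocyclised compound: ring B closed on C4 (fluoride lost), second (4R)-keto lactone arm on C5 still open, Cl on C2 and C6 (not isolated) | Clc1cc(Cl)c(C(=O)C2C(=O)OC[C@@H]2C)c2c1C(=O)C1=C(O2)OC[C@@H]1C | intermediate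
11 | angular chloro-bis(2,3-dihydrofuro[2,3-b]chromen-4-one): ring A with H on C1 and Cl on C2; rings B (C3/C4) and C (C5/C6) are 2-alkoxy-4-pyranones whose C=C is shared with a dihydrofuran O–CH2–CH(CH3); both methyl-bearing carbons (R) | Clc1cc2c(c3c1C(=O)C1=C(O3)OC[C@@H]1C)C(=O)C1=C(O2)OC[C@@H]1C | intermediate
12 | (4-chloro-2,6-dihydroxy-1,3-phenylene)bis{[(4R)-2,4-dimethyl-4,5-dihydrofuran-3-yl]methanone} | Oc1cc(Cl)c(C(=O)C2=C(C)OC[C@@H]2C)c(O)c1C(=O)C1=C(C)OC[C@@H]1C | intermediate
13 | corresponding bis(carbinol), carbinol centres undefined, both dihydrofuran centres (R) (not isolated) | Oc1cc(Cl)c(C(O)C2=C(C)OC[C@@H]2C)c(O)c1C(O)C1=C(C)OC[C@@H]1C | intermediate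
14 | chloro-bis(2H-chromene ketal): rings B and C are 2H-pyrans (benzylic CH=C), each ketal carbon carries CH3, O of ring A and O of ring D or E; C-methyl centres (R); acid-labile ketal carbons drawn (R) | Clc1cc2O[C@@]3(C)OC[C@H](C)C3=Cc2c2O[C@@]3(C)OC[C@H](C)C3=Cc12 | intermediate
15 | chloro-bis(furochroman ketal): as the target core with Cl on C2 and H on C1; in each cis-fused unit C-methyl carbon (R), ring-fusion CH (R), ketal carbon (R) | Clc1cc2O[C@@]3(C)OC[C@H](C)[C@H]3Cc2c2O[C@@]3(C)OC[C@H](C)[C@H]3Cc12 | intermediate
16 | bis(furochroman ketal) phenol: as 15 with OH on C2 | Oc1cc2O[C@@]3(C)OC[C@H](C)[C@H]3Cc2c2O[C@@]3(C)OC[C@H](C)[C@H]3Cc12 | intermediate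
17 | 4-bromophenol | Oc1ccc(Br)cc1 | starting material
18 | prenyl bromide | CC(C)=CCBr | starting material
19 | 4-bromo-2-(3-methylbut-2-en-1-yl)phenol | CC(C)=CCc1cc(Br)ccc1O | intermediate
20 | [4-bromo-2-(3-methylbut-2-en-1-yl)phenoxy](tert-butyl)dimethylsilane | CC(C)=CCc1cc(Br)ccc1O[Si](C)(C)C(C)(C)C | intermediate
21 | (R)-{4-bromo-2-[(3,3-dimethyloxiran-2-yl)methyl]phenoxy}(tert-butyl)dimethylsilane | CC1(C)O[C@@H]1Cc1cc(Br)ccc1O[Si](C)(C)C(C)(C)C | intermediate
22 | (R)-4-bromo-2-[(3,3-dimethyloxiran-2-yl)methyl]phenol, as its phenoxide (not isolated) | CC1(C)O[C@@H]1Cc1cc(Br)ccc1O | intermediate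
23 | (S)-2-(5-bromo-2,3-dihydrobenzofuran-2-yl)propan-2-ol | CC(C)(O)[C@@H]1Cc2cc(Br)ccc2O1 | intermediate
24 | (S)-5-bromo-2-(prop-1-en-2-yl)-2,3-dihydrobenzofuran | C=C(C)[C@@H]1Cc2cc(Br)ccc2O1 | intermediate
25 | (S)-[2-(prop-1-en-2-yl)-2,3-dihydrobenzofuran-5-yl]lithium (not isolated) | C=C(C)[C@@H]1Cc2cc([Li])ccc2O1 | intermediate
26 | (S)-[2-(prop-1-en-2-yl)-2,3-dihydrobenzofuran-5-yl]methanol | C=C(C)[C@@H]1Cc2cc(CO)ccc2O1 | intermediate
27 | CNP0131395.1 | C=C(C)[C@@H]1Cc2cc(Cc3c(O)c4c(c5c3O[C@@]3(C)OC[C@H](C)[C@H]3C5)O[C@@]3(C)OC[C@H](C)[C@H]3C4)ccc2O1 | target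

**Step count**

Total step count: 15. Longest linear sequence: 9 steps (steps 1 to 8 and 15).

**Steps most likely to fail**

Step 5. The doubly oxygenated β-carbon may be too poor an acceptor, so the cuprate may not react or may attack the pyranone carbonyl in the 1,2-sense. The second unit is further deactivated once the first aryloxide has been released.
Fallback, setting out from 11: activate the chromenones as cations, the established way to bring carbon nucleophiles to C2 of chromones.
- O-Silylation of both pyranone carbonyl groups with tBuMe2SiOTf in CH2Cl2 gives the bis(4-silyloxybenzopyrylium) bis(triflate) F1.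
- MeMgBr adds to the cationic ketal-to-be carbons to give the bis(silyl enol ether) ketal F2.
- Bu4NF buffered with AcOH frees the enolates, which lose the ring A aryloxide. The sequence comes back to the route at 12.

Step 4. The cascade may stall after the first ring closure, because the stabilised enolate oxygen is a weak nucleophile toward the aryl chloride. Material may also be lost by O-acylation of the enolate.
Fallback, setting out from 6 and 7: run the events one at a time.
- Stop the acylation at 0 °C and isolate bis(keto lactone) 9.
- Close ring B with K2CO3 in DMF at room temperature to give 10.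
- Close ring C by a copper-catalysed intramolecular Ullmann-type O-arylation of the 1,3-dicarbonyl unit (CuI, 1,10-phenanthroline, Cs2CO3, dioxane, 100 °C). This comes back to the route at 11 and makes no compound outside the list (F0).

Step 15. The Lewis acid may cause migration of a ketal to the now free phenol oxygen, protonation of the isopropenyl group, ionisation of the allylic aryl ether, or O-benzylation instead of C-benzylation.
Fallback, setting out from 16 and from aryllithium 25 (made from 24): use only basic conditions.
- ortho-Formylation of 16 with MgCl2, Et3N and paraformaldehyde (Casnati–Skattebøl) gives the salicylaldehyde F3.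
- Boc2O, (iPr)2NEt and DMAP give the aryl tert-butyl carbonate F4.
- Aryllithium 25 adds to the aldehyde at −78 °C. MgBr2·OEt2 then triggers carbonate migration and loss of tert-butyl carbonate to give the o-quinone methide F5.
- NaBH4 reduces F5 at the exocyclic carbon, and the sequence comes back to the route at 27.

Further compounds
F1 | step 5 | bis(4-tert-butyldimethylsilyloxybenzopyrylium) bis(triflate) of 11, both methyl-bearing carbons (R) | Clc1cc2[O+]=C3OC[C@H](C)C3=C(O[Si](C)(C)C(C)(C)C)c2c2[O+]=C3OC[C@H](C)C3=C(O[Si](C)(C)C(C)(C)C)c12.[O-]S(=O)(=O)C(F)(F)F.[O-]S(=O)(=O)C(F)(F)F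
F2 | step 5 | bis(silyl enol ether) ketal, C-methyl centres (R), ketal carbons drawn (R) | Clc1cc2O[C@@]3(C)OC[C@H](C)C3=C(O[Si](C)(C)C(C)(C)C)c2c2O[C@@]3(C)OC[C@H](C)C3=C(O[Si](C)(C)C(C)(C)C)c12
F0 | step 4 | none | none
F3 | step 15 | salicylaldehyde: 16 with CHO on C1 | O=Cc1c(O)c2c(c3c1O[C@@]1(C)OC[C@H](C)[C@H]1C3)O[C@@]1(C)OC[C@H](C)[C@H]1C2
F4 | step 15 | aryl tert-butyl carbonate of F3 | O=Cc1c(OC(=O)OC(C)(C)C)c2c(c3c1O[C@@]1(C)OC[C@H](C)[C@H]1C3)O[C@@]1(C)OC[C@H](C)[C@H]1C2
F5 | step 15 | o-quinone methide (C2=O, C1=CH–aryl), alkene geometry undefined | C=C(C)[C@@H]1Cc2cc(C=C3C(=O)C4=C(C5=C3O[C@@]3(C)OC[C@H](C)[C@H]3C5)O[C@@]3(C)OC[C@H](C)[C@H]3C4)ccc2O1
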